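## Analysis of the target

Carbon numbers follow the ten-membered ring of target 36 and are kept for every intermediate: epoxide C1–C10 (C14 methyl on C10), Z alkene C4=C5 (C15 methyl on C4), angelate on C6, γ-lactone from C8–O through C7 and C11 to the C12 carbonyl, and C11 bearing the C13 methyl and the second angelate. The six stereocentres are 1R,6R,7S,8R,10R,11R. C6, C7 and C8 are contiguous, with O6 and C11 on one face of the ring and O8 on the other, so the lactone is trans-fused. C11 is a fully substituted carbinol outside the ring, and the epoxide is the trans epoxide of an E alkene. The angelates isomerise to tiglates under nucleophilic catalysis or heat, and the epoxide is opened by acid. The C1=C10/C4=C5 1,5-diene of the late intermediates is prone to transannular cyclisation and Cope rearrangement. C7–H sits between oxygenated C6, C8 and C11, so β-elimination threatens whenever C6 is a ketone. The main difficulty is a ten-membered ring with two trisubstituted alkenes of opposite geometry, which direct closure controls poorly, together with the tertiary C11 carbinol and the C6 carbinol on a flexible ring. The strategy rests on the 1,3-relationship between C6 and the C1=C10 alkene. An extra C6–C10 bond divides the ring into a cycloheptene (C6, C5, C4, C3, C2, C1, C10), which can only hold C4=C5 as Z, and a cyclopentane (C6, C7, C8, C9, C10) carrying C7 and C8. An alkoxide on C6 and a leaving group on C1 make that bond cleavable again.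

## Retrosynthetic reasoning

36 ⇒ 35. The two C–O bonds of the epoxide are cut last, because the epoxide is the most fragile group. The forward step must pick C1=C10 over C4=C5 and the angelate alkenes, and must deliver oxygen to one face under reagent control.

35 ⇒ 33 ⇒ 31 ⇒ 28. The C11 ester, the lactone C12–O8 bond and the C12 oxidation level are removed in turn. O6 and O8 are both γ to C12, so O6 must already carry its angelate when O8 is freed; only then can lactonisation go to O8 alone. C12 is raised to the acid while O8 is still silylated, so no oxidant meets a free secondary alcohol.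

28 ⇒ 26 ⇒ 25. The C6 ester and the C6–H bond are cut back to the enone. This gives C6 as a ketone conjugated to the Z alkene, the form in which the key step delivers it, and leaves its configuration to a 1,2-reduction.

25 ⇒ 23 (key disconnection). The C6–C10 bond is reconnected and C1 receives a sulfonate. The ten-membered ring then becomes the bond shared by a five- and a seven-membered ring, so it never has to be closed. Z at C4=C5 is stored in the cycloheptene and E at C1=C10 in the relative configuration of C1 and C10.

23 ⇒ 22 ⇒ 21. The mesylate comes from the 1R alcohol, and this from the C1 ketone. C1 is not set in the aldol that makes C10–C1, because a closed transition state of the ring enolate would place the hydroxyl trans to the C10 methyl on the later seven-membered ring. That epimer cannot give the E alkene. A reagent-controlled reduction of a ketone flanked by a quaternary carbon and a methylene is the dependable alternative.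

21 ⇒ 20 ⇒ 19 ⇒ 18. These are protecting-group and redox adjustments. The C11/C12 diol is held as an acetonide, which has no acidic proton, no migrating silyl group and no electrophilic carbonyl near the C6 alkoxide. The diol is obtained from the C12 ester once C6 is no longer a ketone.

18 ⇒ 16. The C5–C6 bond is cut. Forward, the Z alkenyl iodide adds as an alkenylmetal to the C6 ketone from the face of its own tether. This closes the seven-membered ring, makes the ring fusion cis and keeps C4=C5 as Z. C1 must be a carbinol at this stage, since a C1 ketone would be attacked first to give a five-membered ring.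

16 ⇒ 13 + 14. The C7–C11 bond is cut as an aldol between the C6 enol silane and pyruvate 14. C7 is set by the neighbouring C8 silyloxy group and C11 by a chiral Lewis acid, so the tertiary carbinol does not depend on the facial preference of an unsymmetrical ketone.

13 ⇒ 12 ⇒ 4 + 11. The C10–C1 bond is cut as a Mukaiyama aldol of the tetrasubstituted enol silane 4 with aldehyde 11. This makes the quaternary C10 anti to the C8 silyloxy group before C7 is substituted.

4 ⇒ 3 ⇒ 2 ⇒ 1. The C10 methyl is introduced on the enone by iodination and cross-coupling. 1,4-Hydrosilylation then gives the C6/C10 enol silane as a single regioisomer. C8 comes from the chiral pool with 1.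

11 ⇒ 10 ⇒ 5 + 6. The C3–C4 bond is cut. Syn carbometalation of propyne 6 by the organocopper from 5, followed by iodination, fixes the Z geometry of the alkenyl iodide.

## Alternatives that were turned down

Alternative 1: This route cuts C7–C8 and the lactone C12–O8 bond together. A boron enolate at C7 of a chiral-pool hydroxy diacid unit, which already holds C11, would add to a C8 aldehyde carrying the whole C9–C10–C1–C5 dienyl iodide chain, in an auxiliary-controlled syn aldol. The aldolate would then close the lactone to give A1. In its favour, it is convergent, C11 comes from the pool without any catalyst-controlled step, and C7, C8 and the lactone arise in one operation. On these points it is stronger than the chosen route, which spends a catalytic aldol and several redox steps on C11 and C12. Against it, the C7 enolate has the C11 oxygen in the β-position and can eliminate. The aldehyde partner is β,γ-unsaturated and drifts into conjugation. Above all, A1 is still acyclic in the ten-membered sense: the ring must be closed at C5–C6 by a macrocyclisation onto a C6 carbonyl, with transannular strain and an uncontrolled C6 carbinol. The chosen route offers instead a ring that is released by a unimolecular fragmentation with both alkene geometries fixed in advance.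

Alternative 2: This route forms C2–C3 and breaks C5–C10 in an anionic oxy-Cope rearrangement of a six-membered-ring potassium alkoxide from the terpene pool. The C4=C5 enolate is trapped as enol triflate A2. In its favour, it also uncovers the ring by a sigmatropic process and does not close it, it starts from a cheap chiral cyclohexenone, and it could be shorter up to the ring-forming step. Against it, the substrate needs two adjacent fully substituted carbons (C5 and C10) with both alkenyl arms cis. The C4=C5 geometry depends on a chair-versus-boat preference of a crowded transition state. The C6 oxygen must be installed beforehand and then sits β to the new enolate, where it can be eliminated. The triflate on C5 has to be reduced off afterwards. In the chosen route C4=C5 is Z because a cycloheptene allows nothing else, and C6 appears as a ketone ready for reduction; that certainty is judged worth the extra steps.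

Alternative 3: This route cuts C6–C7. Lithiation at C6 of a thirteen-membered bis-allylic ether, with oxygen between C6 and C13, would trigger a [2,3]-Wittig shift. The shift contracts the ring to dienol A3 with C6–OH and a C11=C13 methylene. In its favour, closing a macrocyclic ether is easier than closing the carbocycle. C6–OH and the C6–C7 bond arise together, and the free C6 hydroxyl is ready for acylation. It is likely the shortest of the four and stronger on step economy. Against it, both α-oxy allylic positions (C6 and C13) can be lithiated, and a [1,2]-shift competes. C6 and C7 are set through a large-ring transition state whose preference cannot be predicted with confidence. C11 must later be made by a substrate-controlled functionalisation of a 1,1-disubstituted alkene on the flexible ring. The chosen route has a single, well-defined stereoelectronic requirement in its ring-forming step and sets C11 early under catalyst control.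

Key step: step 15

Assumption (remark on the chemistry): the C1 carbinol of 12–20 is carried as both epimers and drawn without configuration, because it is oxidised in step 12 and reset in step 13.

## Route

Step 1
Reactants: 1 (S)-4-(tert-butyldimethylsilyloxy)cyclopent-2-en-1-one
Product: 2 (S)-4-(tert-butyldimethylsilyloxy)-2-iodocyclopent-2-en-1-one
Conditions: I2, pyridine/CH2Cl2, 0 → 25 °C
Reagents that add atoms: iodine, II
Why: α-Iodination of an enone by conjugate addition of pyridine, iodination of the enolate and elimination; C8 is untouched.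

Step 2
Reactants: 2 (S)-4-(tert-butyldimethylsilyloxy)-2-iodocyclopent-2-en-1-one
Product: 3 (S)-4-(tert-butyldimethylsilyloxy)-2-methylcyclopent-2-en-1-one
Conditions: Me4Sn, PdCl2(PhCN)2 (5 mol%), AsPh3, CuI, NMP, 60 °C
Reagents that add atoms: tetramethylstannane, C[Sn](C)(C)C
Why: Stille coupling of an α-iodoenone installs the C14 methyl on C10 under neutral conditions that do not endanger the γ-silyloxy group.

Step 3
Reactants: 3 (S)-4-(tert-butyldimethylsilyloxy)-2-methylcyclopent-2-en-1-one
Product: 4 (R)-4-(tert-butyldimethylsilyloxy)-2-methyl-1-(triethylsilyloxy)cyclopent-1-ene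
Conditions: Et3SiH, RhCl(PPh3)3 (1 mol%), THF, 50 °C
Reagents that add atoms: triethylsilane, CC[SiH](CC)CC
Why: Rhodium-catalysed 1,4-hydrosilylation of the enone gives the C6/C10 enol silane as one regioisomer without a carbanion at C9 that could expel the C8 silyloxy group; the descriptor at C8 changes by priority only.

Step 4
Reactants: 5 2-(2-bromoethyl)-1,3-dioxolane; 6 propyne
Product: 10 (Z)-2-(4-iodo-3-methylbut-3-en-1-yl)-1,3-dioxolane, via Grignard reagent 7 (not isolated), via alkylcopper 8 (not isolated), via (Z)-alkenylcopper 9 (not isolated)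
Conditions: Mg, THF, 25 °C; CuBr·SMe2, Et2O/Me2S, −45 °C; propyne, −25 °C; I2, −50 → 0 °C
Reagents that add atoms: iodine, II
Why: Normant-type carbocupration adds the alkyl group and copper syn across propyne with copper on the terminal carbon, and iodinolysis with retention gives the iodide cis to the chain, which is the future Z C4=C5.

Step 5
Reactants: 10 (Z)-2-(4-iodo-3-methylbut-3-en-1-yl)-1,3-dioxolane
Product: 11 (Z)-5-iodo-4-methylpent-4-enal
Conditions: 1 M HCl, THF, 25 °C
Reagents that add atoms: water, O
Why: Acid hydrolysis of the dioxolane frees the C1 aldehyde; the alkenyl iodide is inert to dilute acid.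

Step 6
Reactants: 4 (R)-4-(tert-butyldimethylsilyloxy)-2-methyl-1-(triethylsilyloxy)cyclopent-1-ene; 11 (Z)-5-iodo-4-methylpent-4-enal
Product: 12 (2S,4R)-4-(tert-butyldimethylsilyloxy)-2-[(Z)-1-hydroxy-5-iodo-4-methylpent-4-en-1-yl]-2-methylcyclopentan-1-one (both C1 epimers)
Conditions: BF3·OEt2 (1.1 equiv), CH2Cl2, −78 °C
Reagents that add atoms: none
Why: Mukaiyama aldol of the tetrasubstituted enol silane forms C10–C1 and the quaternary C10; the aldehyde should approach anti to the C8 silyloxy group, the only stereocentre on the ring, and any minor C10 epimer can be removed by chromatography at ketone 21 at the latest.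

Step 7
Reactants: 12 (2S,4R)-4-(tert-butyldimethylsilyloxy)-2-[(Z)-1-hydroxy-5-iodo-4-methylpent-4-en-1-yl]-2-methylcyclopentan-1-one
Product: 13 (3R,5S)-3-(tert-butyldimethylsilyloxy)-5-[(Z)-5-iodo-4-methyl-1-(trimethylsilyloxy)pent-4-en-1-yl]-5-methyl-1-(trimethylsilyloxy)cyclopent-1-ene
Conditions: TMSOTf (2.5 equiv), Et3N (4 equiv), CH2Cl2, 0 °C
Reagents that add atoms: trimethylsilyl trifluoromethanesulfonate, C[Si](C)(C)OS(=O)(=O)C(F)(F)F
Why: Soft enolisation can only go towards C7 because C10 is quaternary, and the C1 hydroxyl is capped in the same operation; no strong base is present that could cause retro-aldol cleavage or loss of the C8 silyloxy group.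

Step 8
Reactants: 13 (3R,5S)-3-(tert-butyldimethylsilyloxy)-5-[(Z)-5-iodo-4-methyl-1-(trimethylsilyloxy)pent-4-en-1-yl]-5-methyl-1-(trimethylsilyloxy)cyclopent-1-ene; 14 methyl pyruvate
Product: 16 methyl (2R)-2-[(1R,3S,5R)-5-(tert-butyldimethylsilyloxy)-3-[(Z)-1-hydroxy-5-iodo-4-methylpent-4-en-1-yl]-3-methyl-2-oxocyclopentyl]-2-hydroxypropanoate, via bis(trimethylsilyl) aldol adduct 15 (not isolated)
Conditions: [Cu((R,R)-tBu-box)](OTf)2 (10 mol%; tBu-box = 2,2′-isopropylidenebis(4-tert-butyl-2-oxazoline)), THF, −78 → −40 °C; then 1 M HCl, THF, 0 °C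
Reagents that add atoms: none
Why: Catalytic enantioselective Mukaiyama aldol to a pyruvate chelated on divalent copper; the (R,R) complex exposes the re face of the ketone and sets C11 as R, the enol silane reacts anti to the adjacent C8 silyloxy group to set C7, and the required C7/C11 relationship is the syn one that this reaction class favours, so all three controls should agree.

Step 9
Reactants: 16 methyl (2R)-2-[(1R,3S,5R)-5-(tert-butyldimethylsilyloxy)-3-[(Z)-1-hydroxy-5-iodo-4-methylpent-4-en-1-yl]-3-methyl-2-oxocyclopentyl]-2-hydroxypropanoate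
Product: 18 (6R,7S,8R,10S,11R)-cis-hydroazulene triol ester (1-OH both epimers; 6-OH; 11-OH; C12 methyl ester), via alkenylchromium dichloride 17 (not isolated)
Conditions: CrCl2 (6 equiv), NiCl2 (2 mol%), DMSO, 25 °C
Reagents that add atoms: none
Why: Intramolecular Nozaki–Hiyama–Kishi addition: zerovalent nickel inserts into the C–I bond, the alkenyl group passes to trivalent chromium and adds to the C6 ketone from the face of its C10 tether, closing the seven-membered ring with cis fusion (6-OH cis to the C10 methyl) and retaining Z at C4=C5; free hydroxyls and the ester are tolerated.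

Step 10
Reactants: 18 (6R,7S,8R,10S,11R)-cis-hydroazulene triol ester
Product: 19 (6R,7S,8R,10S,11R)-cis-hydroazulene tetraol (1-OH both epimers; 6-OH; 11-OH; 12-OH)
Conditions: LiBH4, THF, 0 → 25 °C
Reagents that add atoms: none
Why: Borohydride reduction of the α-hydroxy ester to the 11,12-diol; no other reducible group remains once C6 is a carbinol.

Step 11
Reactants: 19 (6R,7S,8R,10S,11R)-cis-hydroazulene tetraol
Product: 20 (6R,7S,8R,10S,11R)-cis-hydroazulene-1,6-diol 11,12-acetonide (1-OH both epimers)
Conditions: 2,2-dimethoxypropane (1.5 equiv), PPTS (5 mol%), CH2Cl2, 0 °C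
Reagents that add atoms: 2,2-dimethoxypropane, COC(C)(C)OC
Why: Acetal exchange is fastest at the terminal 1,2-diol with its primary hydroxyl; the 1,6-diol would need the hindered tertiary allylic hydroxyl and should stay free.

Step 12
Reactants: 20 (6R,7S,8R,10S,11R)-cis-hydroazulene-1,6-diol 11,12-acetonide
Product: 21 (6R,7S,8R,10R,11R)-6-hydroxy-cis-hydroazulen-1-one 11,12-acetonide
Conditions: Dess–Martin periodinane, NaHCO3, CH2Cl2, 0 → 25 °C
Reagents that add atoms: none
Why: Dess–Martin oxidation of the only secondary alcohol merges the C1 epimers; the tertiary C6 hydroxyl cannot be oxidised, and the buffered neutral medium avoids retro-aldol cleavage of the β-hydroxy ketone.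

Step 13
Reactants: 21 (6R,7S,8R,10R,11R)-6-hydroxy-cis-hydroazulen-1-one 11,12-acetonide
Product: 22 (1R,6R,7S,8R,10S,11R)-cis-hydroazulene-1,6-diol 11,12-acetonide
Conditions: (S)-2-methyl-CBS-oxazaborolidine (0.5 equiv), catecholborane (3 equiv), toluene, −78 → −40 °C
Reagents that add atoms: none
Why: Corey–Bakshi–Shibata reduction of a ketone whose flanks (quaternary C10 against the C2 methylene) are as different as in tert-alkyl methyl ketones; the (S) catalyst gives the 1R alcohol, cis to the C10 methyl and the 6-OH, and the background reduction of a β-hydroxy ketone by catecholborane tends to the same 1,3-syn diol.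

Step 14
Reactants: 22 (1R,6R,7S,8R,10S,11R)-cis-hydroazulene-1,6-diol 11,12-acetonide
Product: 23 (1R,6R,7S,8R,10S,11R)-6-hydroxy-cis-hydroazulen-1-yl methanesulfonate 11,12-acetonide
Conditions: MsCl, Et3N, CH2Cl2, −20 °C
Reagents that add atoms: methanesulfonyl chloride, CS(=O)(=O)Cl
Why: Sulfonylation through the sulfene takes the secondary C1 hydroxyl and leaves the tertiary ring-fusion hydroxyl free; the neutral alcohol does not fragment.

Step 15
Reactants: 23 (1R,6R,7S,8R,10S,11R)-6-hydroxy-cis-hydroazulen-1-yl methanesulfonate 11,12-acetonide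
Product: 25 (7R,8R,11R)-(4Z,1(10)E)-cyclodecadien-6-one with 8-OTBS and 11,12-acetonide, via potassium alkoxide 24 (not isolated)
Conditions: KOtBu (1.0 equiv, added slowly), THF, −20 → 0 °C; pH 7 buffer quench
Reagents that add atoms: none
Why: The base turns the tertiary C6 hydroxyl into alkoxide 24; in the conformer with the C1 mesylate equatorial on the seven-membered ring, C1–O is antiperiplanar to C6–C10, so the oxygen lone pair pushes in, C6–C10 breaks and mesylate leaves in one concerted heterolytic step that forms C6=O and C1=C10. The closest known reaction is the Wharton-type Grob fragmentation of bicyclic 1,3-diol monosulfonates to medium-ring alkenones. No σ bond is formed: the ten-membered ring appears by scission of the bond shared by the five- and seven-membered rings, so there is no closure mode and no entropic penalty. No stereocentre is created; C1, C6 and C10 become trigonal, and C7, C8 and C11 are untouched. E geometry at C1=C10 follows from the 1R,10S relationship, which puts C2 gauche to the C10 methyl and anti to C9 in the reactive conformer, and Z at C4=C5 is inherited from the cycloheptene. The step needs fragmentation to outrun proton transfer to the new ketone, whose C7–H lies between two β-oxygens, and silyl migration from O8 to O6. This is secured because each equivalent of base ends as potassium mesylate, by the low temperature, and because O6 and the mesylate are cis, which rules out oxetane formation by backside attack.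

Step 16
Reactants: 25 (7R,8R,11R)-(4Z,1(10)E)-cyclodecadien-6-one with 8-OTBS and 11,12-acetonide
Product: 26 (6R,7R,8R,11R)-(4Z,1(10)E)-cyclodecadien-6-ol with 8-OTBS and 11,12-acetonide
Conditions: (R)-2-methyl-CBS-oxazaborolidine (1.0 equiv), catecholborane (2 equiv), toluene, −78 °C
Reagents that add atoms: none
Why: Corey–Bakshi–Shibata 1,2-reduction of the enone; with the conjugated alkenyl flank acting as the large group, as is usual for enones, the (R) catalyst delivers hydride to give 6R, and the mild boron hydride leaves the C7–H acidity unused.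

Step 17
Reactants: 26 (6R,7R,8R,11R)-(4Z,1(10)E)-cyclodecadien-6-ol with 8-OTBS and 11,12-acetonide
Product: 28 (6R,7R,8R,11R)-6-angeloyloxy-(4Z,1(10)E)-cyclodecadiene with 8-OTBS and 11,12-acetonide, via lithium alkoxide 27 (not isolated)
Conditions: LiHMDS (1.05 equiv), THF, −78 °C; angelic anhydride (1.5 equiv), −78 → 0 °C
Reagents that add atoms: angelic anhydride, C/C=C(/C)C(=O)OC(=O)/C(C)=C\C
Why: O-acylation of the lithium alkoxide by the anhydride needs no nucleophilic catalyst, so the Z geometry of the angeloyl group should be kept, and the low temperature avoids Cope rearrangement of the 1,5-diene and silyl migration from O8.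

Step 18
Reactants: 28 (6R,7R,8R,11R)-6-angeloyloxy-(4Z,1(10)E)-cyclodecadiene with 8-OTBS and 11,12-acetonide
Product: 29 (6R,7R,8R,11R)-6-angeloyloxy-8-OTBS-(4Z,1(10)E)-cyclodecadiene-11,12-diol
Conditions: PPTS (0.3 equiv), MeOH, 40 °C
Reagents that add atoms: none
Why: Mild acid-catalysed acetal exchange removes the terminal acetonide, while the secondary silyl ether, the allylic ester and the diene should survive this weak acid.

Step 19
Reactants: 29 (6R,7R,8R,11R)-6-angeloyloxy-8-OTBS-(4Z,1(10)E)-cyclodecadiene-11,12-diol
Product: 30 (6R,7R,8R,11R)-6-angeloyloxy-8-OTBS-11-hydroxy-(4Z,1(10)E)-cyclodecadien-12-al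
Conditions: SO3·pyridine, DMSO, iPr2NEt, CH2Cl2, 0 °C
Reagents that add atoms: none
Why: Parikh–Doering oxidation takes the primary C12 alcohol to the aldehyde; the tertiary C11 hydroxyl is inert, O8 is still silylated, and an activated-DMSO oxidant does not cleave the vicinal diol as hypervalent iodine or periodate could.

Step 20
Reactants: 30 (6R,7R,8R,11R)-6-angeloyloxy-8-OTBS-11-hydroxy-(4Z,1(10)E)-cyclodecadien-12-al
Product: 31 (6R,7R,8R,11R)-6-angeloyloxy-8-OTBS-11-hydroxy-(4Z,1(10)E)-cyclodecadien-12-oic acid
Conditions: NaClO2, NaH2PO4, 2-methyl-2-butene (excess), tBuOH/H2O, 0 → 25 °C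
Reagents that add atoms: sodium chlorite, [Na+].[O-]Cl=O
Why: Pinnick oxidation of the non-enolisable α-hydroxy aldehyde; the alkene scavenger takes up hypochlorous acid before it can reach the ring alkenes.

Step 21
Reactants: 31 (6R,7R,8R,11R)-6-angeloyloxy-8-OTBS-11-hydroxy-(4Z,1(10)E)-cyclodecadien-12-oic acid
Product: 33 (6R,7S,8R,11R)-6-angeloyloxy-11-hydroxy-(4Z,1(10)E)-cyclodecadien-12,8-olide, via dihydroxy acid 32 (not isolated)
Conditions: HF·pyridine, pyridine, THF, 0 → 25 °C; then PPTS (cat.), CH2Cl2, 25 °C
Reagents that add atoms: none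
Why: Buffered fluoride frees the C8 hydroxyl, and the γ-hydroxy acid closes to the five-membered lactone; O6 is acylated, so only the 12,8-olide can form, and acidic conditions prevent acyl migration from O6.

Step 22
Reactants: 33 (6R,7S,8R,11R)-6-angeloyloxy-11-hydroxy-(4Z,1(10)E)-cyclodecadien-12,8-olide
Product: 35 (6R,7S,8R,11R)-6,11-bis(angeloyloxy)-(4Z,1(10)E)-cyclodecadien-12,8-olide, via lithium alkoxide 34 (not isolated)
Conditions: LiHMDS (1.05 equiv), THF, −78 °C; angelic anhydride (2 equiv), −78 → 0 °C
Reagents that add atoms: angelic anhydride, C/C=C(/C)C(=O)OC(=O)/C(C)=C\C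
Why: The tertiary α-hydroxy lactone is the most acidic site and has no α-proton, so its alkoxide forms selectively and is acylated without nucleophilic catalysis; a transfer of the C6 acyl group to O11 would be repaired by the excess anhydride and lead to the same product.

Step 23
Reactants: 35 (6R,7S,8R,11R)-6,11-bis(angeloyloxy)-(4Z,1(10)E)-cyclodecadien-12,8-olide
Product: 36 target (1R,6R,7S,8R,10R,11R)-1,10-epoxy-6,11-bis(angeloyloxy)-(4Z)-cyclodecen-12,8-olide
Conditions: 1,2:4,5-di-O-isopropylidene-β-D-erythro-2,3-hexodiulo-2,6-pyranose (D-fructose-derived Shi ketone, 0.3 equiv), Oxone (KHSO5), K2CO3, Bu4NHSO4, MeCN/dimethoxymethane/aqueous buffer (pH 10.5), 0 °C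
Reagents that add atoms: potassium peroxymonosulfate, [K+].[O-]S(=O)(=O)OO
Why: Shi epoxidation: the chiral dioxirane attacks the electron-rich E-trisubstituted C1=C10 through a spiro transition state that gives R,R epoxides from E alkenes of this substitution pattern; C4=C5 (Z, next to an allylic ester) and the conjugated angelate alkenes react far more slowly.

## Compound list

1 | (S)-4-(tert-butyldimethylsilyloxy)cyclopent-2-en-1-one | O=C1C=C[C@@H](O[Si](C)(C)C(C)(C)C)C1 | starting material
2 | (S)-4-(tert-butyldimethylsilyloxy)-2-iodocyclopent-2-en-1-one | O=C1C(I)=C[C@@H](O[Si](C)(C)C(C)(C)C)C1 | intermediate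
3 | (S)-4-(tert-butyldimethylsilyloxy)-2-methylcyclopent-2-en-1-one | O=C1C(C)=C[C@@H](O[Si](C)(C)C(C)(C)C)C1 | intermediate
4 | (R)-4-(tert-butyldimethylsilyloxy)-2-methyl-1-(triethylsilyloxy)cyclopent-1-ene | CC[Si](CC)(CC)OC1=C(C)C[C@@H](O[Si](C)(C)C(C)(C)C)C1 | intermediate
5 | 2-(2-bromoethyl)-1,3-dioxolane | BrCCC1OCCO1 | starting material
6 | propyne | CC#C | starting material
7 | [2-(1,3-dioxolan-2-yl)ethyl]magnesium bromide | Br[Mg]CCC1OCCO1 | intermediate
8 | [2-(1,3-dioxolan-2-yl)ethyl]copper (MgBr2 complex) | [Cu]CCC1OCCO1 | intermediate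
9 | (Z)-[4-(1,3-dioxolan-2-yl)-2-methylbut-1-en-1-yl]copper | [Cu]/C=C(C)\CCC1OCCO1 | intermediate
10 | (Z)-2-(4-iodo-3-methylbut-3-en-1-yl)-1,3-dioxolane | I/C=C(C)\CCC1OCCO1 | intermediate
11 | (Z)-5-iodo-4-methylpent-4-enal | O=CCC/C(C)=C\I | intermediate
12 | (2S,4R)-4-(tert-butyldimethylsilyloxy)-2-[(Z)-1-hydroxy-5-iodo-4-methylpent-4-en-1-yl]-2-methylcyclopentan-1-one (both carbinol epimers) | O=C1C[C@H](O[Si](C)(C)C(C)(C)C)C[C@@]1(C)C(O)CC/C(C)=C\I | intermediate
13 | (3R,5S)-3-(tert-butyldimethylsilyloxy)-5-[(Z)-5-iodo-4-methyl-1-(trimethylsilyloxy)pent-4-en-1-yl]-5-methyl-1-(trimethylsilyloxy)cyclopent-1-ene | C[Si](C)(C)OC1=C[C@H](O[Si](C)(C)C(C)(C)C)C[C@@]1(C)C(O[Si](C)(C)C)CC/C(C)=C\I | intermediate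
14 | methyl pyruvate | CC(=O)C(=O)OC | starting material
15 | methyl (2R)-2-[(1R,3S,5R)-5-(tert-butyldimethylsilyloxy)-3-[(Z)-5-iodo-4-methyl-1-(trimethylsilyloxy)pent-4-en-1-yl]-3-methyl-2-oxocyclopentyl]-2-(trimethylsilyloxy)propanoate | O=C1[C@@H]([C@@](C)(O[Si](C)(C)C)C(=O)OC)[C@H](O[Si](C)(C)C(C)(C)C)C[C@@]1(C)C(O[Si](C)(C)C)CC/C(C)=C\I | intermediate
16 | methyl (2R)-2-[(1R,3S,5R)-5-(tert-butyldimethylsilyloxy)-3-[(Z)-1-hydroxy-5-iodo-4-methylpent-4-en-1-yl]-3-methyl-2-oxocyclopentyl]-2-hydroxypropanoate | O=C1[C@@H]([C@@](C)(O)C(=O)OC)[C@H](O[Si](C)(C)C(C)(C)C)C[C@@]1(C)C(O)CC/C(C)=C\I | intermediate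
17 | alkenylchromium dichloride of 16 (CrCl2 in place of iodine on C5) | O=C1[C@@H]([C@@](C)(O)C(=O)OC)[C@H](O[Si](C)(C)C(C)(C)C)C[C@@]1(C)C(O)CC/C(C)=C\[Cr](Cl)Cl | intermediate
18 | (6R,7S,8R,10S,11R)-cis-hydroazulene (cycloheptene C6–C5=C4–C3–C2–C1–C10, cyclopentane C6–C7–C8–C9–C10): 1-OH (both epimers), 6-OH, 8-OTBS, 4- and 10-methyl, C7 bearing C11(OH)(CH3)CO2CH3 | O[C@@]12C=C(C)CCC(O)[C@]1(C)C[C@@H](O[Si](C)(C)C(C)(C)C)[C@@H]2[C@@](C)(O)C(=O)OC | intermediate
19 | (6R,7S,8R,10S,11R)-cis-hydroazulene tetraol: as 18 with C7 bearing C11(OH)(CH3)CH2OH | O[C@@]12C=C(C)CCC(O)[C@]1(C)C[C@@H](O[Si](C)(C)C(C)(C)C)[C@@H]2[C@@](C)(O)CO | intermediate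
20 | (6R,7S,8R,10S,11R)-cis-hydroazulene-1,6-diol (1-OH both epimers), 8-OTBS, C7 bearing (4R)-2,2,4-trimethyl-1,3-dioxolan-4-yl | O[C@@]12C=C(C)CCC(O)[C@]1(C)C[C@@H](O[Si](C)(C)C(C)(C)C)[C@@H]2[C@]3(C)COC(C)(C)O3 | intermediate
21 | (6R,7S,8R,10R,11R)-6-hydroxy-cis-hydroazulen-1-one, 8-OTBS, 11,12-acetonide | O[C@@]12C=C(C)CCC(=O)[C@]1(C)C[C@@H](O[Si](C)(C)C(C)(C)C)[C@@H]2[C@]3(C)COC(C)(C)O3 | intermediate
22 | (1R,6R,7S,8R,10S,11R)-cis-hydroazulene-1,6-diol, 8-OTBS, 11,12-acetonide | O[C@@]12C=C(C)CC[C@@H](O)[C@]1(C)C[C@@H](O[Si](C)(C)C(C)(C)C)[C@@H]2[C@]3(C)COC(C)(C)O3 | intermediate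
23 | (1R,6R,7S,8R,10S,11R)-6-hydroxy-cis-hydroazulen-1-yl methanesulfonate, 8-OTBS, 11,12-acetonide | O[C@@]12C=C(C)CC[C@@H](OS(C)(=O)=O)[C@]1(C)C[C@@H](O[Si](C)(C)C(C)(C)C)[C@@H]2[C@]3(C)COC(C)(C)O3 | intermediate
24 | potassium C6 alkoxide of 23 | [K+].[O-][C@@]12C=C(C)CC[C@@H](OS(C)(=O)=O)[C@]1(C)C[C@@H](O[Si](C)(C)C(C)(C)C)[C@@H]2[C@]3(C)COC(C)(C)O3 | intermediate
25 | (7R,8R,11R)-(4Z,1(10)E)-4,10-dimethylcyclodeca-4,1(10)-dien-6-one, 8-OTBS, C7 bearing (4R)-2,2,4-trimethyl-1,3-dioxolan-4-yl | O=C1/C=C(/C)CC/C=C(\C)C[C@@H](O[Si](C)(C)C(C)(C)C)[C@@H]1[C@]2(C)COC(C)(C)O2 | intermediate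
26 | (6R,7R,8R,11R)-dien-6-ol corresponding to 25 | O[C@@H]1/C=C(/C)CC/C=C(\C)C[C@@H](O[Si](C)(C)C(C)(C)C)[C@@H]1[C@]2(C)COC(C)(C)O2 | intermediate
27 | lithium C6 alkoxide of 26 | [Li+].[O-][C@@H]1/C=C(/C)CC/C=C(\C)C[C@@H](O[Si](C)(C)C(C)(C)C)[C@@H]1[C@]2(C)COC(C)(C)O2 | intermediate
28 | (6R,7R,8R,11R)-6-angelate of 26 | C/C=C(/C)C(=O)O[C@@H]1/C=C(/C)CC/C=C(\C)C[C@@H](O[Si](C)(C)C(C)(C)C)[C@@H]1[C@]2(C)COC(C)(C)O2 | intermediate
29 | (6R,7R,8R,11R)-6-angeloyloxy-8-OTBS-diene-11,12-diol | C/C=C(/C)C(=O)O[C@@H]1/C=C(/C)CC/C=C(\C)C[C@@H](O[Si](C)(C)C(C)(C)C)[C@@H]1[C@@](C)(O)CO | intermediate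
30 | (6R,7R,8R,11R)-6-angeloyloxy-8-OTBS-11-hydroxy-dien-12-al | C/C=C(/C)C(=O)O[C@@H]1/C=C(/C)CC/C=C(\C)C[C@@H](O[Si](C)(C)C(C)(C)C)[C@@H]1[C@@](C)(O)C=O | intermediate
31 | (6R,7R,8R,11R)-6-angeloyloxy-8-OTBS-11-hydroxy-dien-12-oic acid | C/C=C(/C)C(=O)O[C@@H]1/C=C(/C)CC/C=C(\C)C[C@@H](O[Si](C)(C)C(C)(C)C)[C@@H]1[C@@](C)(O)C(=O)O | intermediate
32 | (6R,7S,8R,11R)-6-angeloyloxy-8,11-dihydroxy-dien-12-oic acid | C/C=C(/C)C(=O)O[C@@H]1/C=C(/C)CC/C=C(\C)C[C@@H](O)[C@@H]1[C@@](C)(O)C(=O)O | intermediate
33 | (6R,7S,8R,11R)-6-angeloyloxy-11-hydroxy-(4Z,1(10)E)-dien-12,8-olide | C/C=C(/C)C(=O)O[C@@H]1/C=C(/C)CC/C=C(\C)C[C@H]2OC(=O)[C@](C)(O)[C@H]12 | intermediate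
34 | lithium C11 alkoxide of 33 | [Li+].C/C=C(/C)C(=O)O[C@@H]1/C=C(/C)CC/C=C(\C)C[C@H]2OC(=O)[C@](C)([O-])[C@H]12 | intermediate
35 | (6R,7S,8R,11R)-6,11-bis(angeloyloxy)-(4Z,1(10)E)-dien-12,8-olide | C/C=C(/C)C(=O)O[C@@H]1/C=C(/C)CC/C=C(\C)C[C@H]2OC(=O)[C@](C)(OC(=O)/C(C)=C\C)[C@H]12 | intermediate
36 | CNP0182151.2, (1R,6R,7S,8R,10R,11R)-1,10-epoxy-6,11-bis(angeloyloxy)-(4Z)-en-12,8-olide | C/C=C(/C)C(=O)O[C@@H]1/C=C(/C)CC[C@H]2O[C@]2(C)C[C@H]2OC(=O)[C@](C)(OC(=O)/C(C)=C\C)[C@H]12 | target

## Step count and least certain steps

Total: 23 steps. Longest linear sequence: 21 steps (steps 1–3 and 6–23); steps 4–5 form the side branch to aldehyde 11.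

**Step 15 (key step).** The likely failure is proton transfer from the new C6 ketone to unreacted alkoxide. This would be followed by β-elimination of the C8 silyloxy or C11 alkoxy group, or by epimerisation at C7. A second failure is a slow fragmentation when the conformer with the equatorial mesylate is thinly populated, which lets silyl migration from O8 to O6 compete. Fallback: set out from 23 and silylate the tertiary hydroxyl (TMSOTf, 2,6-lutidine, −78 °C) to the C6 trimethylsilyl ether of the mesylate F1. Anhydrous fluoride (TASF or TBAF, THF, −40 °C) then releases the alkoxide with no alkoxide base in the flask, and the fragmentation returns to the route at 25.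

**Step 9.** The likely failure is protonation of the alkenylchromium species by the free hydroxyls, or its failure to add to the hindered C6 ketone, which lies syn to the C7 side chain. Either ends in simple loss of iodine. Fallback: set out from 15, kept as its bis-silyl ether by a neutral work-up in step 8. Iodine–lithium exchange (tBuLi, 2.1 equiv, THF/Et2O/pentane, −100 °C) gives an alkenyllithium that cyclises onto the ketone to the O1,O11-bis(trimethylsilyl) ether of the bicyclic ester F2. Dilute HCl in THF removes the silyl groups and returns to the route at 18.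

**Step 8.** The likely failure is poor reactivity of the hindered enol silane (quaternary C10 on one side, silyloxy-bearing C8 on the other) towards the copper-bound pyruvate, with loss of facial control as the background reaction takes over. Fallback: set out from 12 and form the dilithium alkoxide–enolate (LDA, 2.2 equiv, THF, −78 °C). Add it to 1-(tert-butyldimethylsilyloxy)propan-2-one to give the monocyclic C11 carbinol with a silylated C12 hydroxyl F3. C11 is then controlled only by the chelated chair transition state and chromatography. Ring closure as in step 9 gives the bicyclic analogue F4, and selective removal of the primary silyl ether (HF·pyridine, 0 °C) returns to the route at 19, with step 10 no longer needed.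

**Step 16.** The likely failure is poor facial selectivity. The branched C7 and the Z-alkenyl flank compete for the role of the large group, and the ring conformation adds its own bias. Fallback: set out from 25. If the 6S alcohol F5 predominates, from this reduction or from a Luche reduction (NaBH4, CeCl3, MeOH, −78 °C), a Mitsunobu esterification with angelic acid (PPh3, DIAD, toluene, 0 °C) inverts C6 and installs the ester in one step, returning at 28.

**Step 22.** The likely failure is incomplete acylation of the hindered tertiary alkoxide, or Z to E isomerisation of an angeloyl group under prolonged basic conditions. Fallback: set out from 33 and esterify the tertiary hydroxyl with 2-[bis(2,2,2-trifluoroethoxy)phosphoryl]propanoic acid (DCC, DMAP, CH2Cl2) to the phosphonate ester F6. No isomerisable alkene is present in the acyl donor at this stage. A Still–Gennari olefination with acetaldehyde (KHMDS, 18-crown-6, THF, −78 °C) then builds the Z alkene on the ester and returns at 35.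

**Step 23.** The likely failure is poor facial selectivity, if the preferred conformation of the ten-membered ring opposes the reagent's preference, together with some oxidation at C4=C5. Fallback: set out from 35 and use a two-step halohydrin sequence, which inverts the facial outcome of electrophilic attack. NBS in THF/H2O at 0 °C should give the bromohydrin F7 (Br on C1, OH on C10). Mild base (Ag2O or K2CO3 in acetone) closes the epoxide with inversion at C1 and returns at 36.

## Further compounds

F1 | step 15 | C6 trimethylsilyl ether of mesylate 23 | C[Si](C)(C)O[C@@]12C=C(C)CC[C@@H](OS(C)(=O)=O)[C@]1(C)C[C@@H](O[Si](C)(C)C(C)(C)C)[C@@H]2[C@]3(C)COC(C)(C)O3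
F2 | step 9 | O1,O11-bis(trimethylsilyl) ether of bicyclic ester 18 | O[C@@]12C=C(C)CCC(O[Si](C)(C)C)[C@]1(C)C[C@@H](O[Si](C)(C)C(C)(C)C)[C@@H]2[C@@](C)(O[Si](C)(C)C)C(=O)OC
F3 | step 8 | (2S,4R)-cyclopentanone 12 carrying at C7 the (R)-1-(tert-butyldimethylsilyloxy)-2-hydroxyprop-2-yl group | O=C1[C@@H]([C@@](C)(O)CO[Si](C)(C)C(C)(C)C)[C@H](O[Si](C)(C)C(C)(C)C)C[C@@]1(C)C(O)CC/C(C)=C\I
F4 | step 8 | cis-hydroazulene triol with 12-O-tert-butyldimethylsilyl ether | O[C@@]12C=C(C)CCC(O)[C@]1(C)C[C@@H](O[Si](C)(C)C(C)(C)C)[C@@H]2[C@@](C)(O)CO[Si](C)(C)C(C)(C)C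
F5 | step 16 | 6S epimer of dienol 26 | O[C@H]1/C=C(/C)CC/C=C(\C)C[C@@H](O[Si](C)(C)C(C)(C)C)[C@@H]1[C@]2(C)COC(C)(C)O2
F6 | step 22 | C11 2-[bis(2,2,2-trifluoroethoxy)phosphoryl]propanoate of 33 | C/C=C(/C)C(=O)O[C@@H]1/C=C(/C)CC/C=C(\C)C[C@H]2OC(=O)[C@](C)(OC(=O)C(C)P(=O)(OCC(F)(F)F)OCC(F)(F)F)[C@H]12
F7 | step 23 | 1-bromo-10-hydroxy bromohydrin of 35 | C/C=C(/C)C(=O)O[C@@H]1/C=C(/C)CC[C@H](Br)[C@@](O)(C)C[C@H]2OC(=O)[C@](C)(OC(=O)/C(C)=C\C)[C@H]12
A1 | alternative 1 | trans-lactone with free C11 hydroxyl, C6 acyl oxazolidinone and dienyl iodide chain on C8 | I/C=C(/C)CC/C=C(\C)C[C@H]1OC(=O)[C@](C)(O)[C@@H]1C(=O)N2C(=O)OC[C@@H]2Cc3ccccc3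
A2 | alternative 2 | ten-membered (4E,1(10)E)-dienyl C5 triflate | COCO[C@@H]1/C(OS(=O)(=O)C(F)(F)F)=C(/C)CC/C=C(\C)C[C@@H](OCc2ccc(OC)cc2)[C@@H]1[C@]3(C)COC(C)(C)O3
A3 | alternative 3 | ten-membered dienol with C7 2-(silyloxymethyl)vinyl group | O[C@@H]1/C=C(/C)CC/C=C(\C)C[C@@H](O[Si](C)(C)C(C)(C)C)[C@@H]1C(=C)CO[Si](C)(C)C(C)(C)C
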